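The runs were computed for an exercise; scatter was added.

Z, charged at 20 mM in north and south-east, puts two questions to you: how it splits in the first minutes, and how far the slower change has gone by the reading.

| setting | beta | eta | north | south-east |
|---|---|---|---|---|
| Z | 13 mM | 30 mM | 20 mM | 20 mM |
| remark | run made earlier | run made earlier |  |  |
| time |  |  | 15 min | 20 min |

| run | time / min | Z / % | Q / % | J / % | L / % | X / % |
|---|---|---|---|---|---|---|
| beta | 2.00 | 19 | 2 | 3 | 26 | 44 |
| beta | 4.00 | 12 | 2 | 12 | 21 | 50 |
| beta | 5.00 | 4 | 1 | 15 | 25 | 55 |
| beta | 8.00 | 4 | 2 | 26 | 17 | 49 |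
| beta | 10.0 | 1 | 5 | 25 | 16 | 50 |
| eta | 2.00 | 14 | 0 | 2 | 44 | 35 |
| eta | 4.00 | 9 | 1 | 9 | 41 | 39 |
| eta | 5.00 | 6 | 1 | 13 | 37 | 40 |
| eta | 8.00 | 0 | 1 | 19 | 37 | 39 |
| eta | 10.0 | 4 | 2 | 21 | 30 | 39 |

(readings scatter by 2 percentage points)

- in percentages every species weighs as the Z in it: one L or Q counts as two
- the numbers in the tables scatter with a standard deviation of 2 percentage points

- which of these there is most of at the end, counted by the Z in it, north (L / X / Q / J)
- which of these there is most of at the end, counted by the Z in it, south-east (L / X / Q / J)
- amount of the one of these that there is most of at the end, in percent of the Z charged, north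
- amount of the one of these that there is most of at the end, in percent of the Z charged, south-east

Take the rungs from the fastest. Z reads 19% in beta and 14% in eta at 2.00 min, and the charge has split into X and L, with more L in eta than in beta.

The next rung is L. It falls from 26% to 16% in beta and from 44% to 30% in eta. Read as a first-order decay, that gives 11.4 min in beta and 14.5 min in eta, although eta holds more than twice the charge. So I carry one number, the drain time h, the half-life of L once Z has split, 12.8 min from both runs together. It is a reading, with their scatter.

The last rung is X, which reads the same at 4.00 min and 10.0 min in each run. I hold it flat.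

Now join the two ends. The early end comes from a straight line between the charges, and the late end from h:

L at 2.00 min, 20 mM: 33.4%
X on its plateau, 20 mM: 45.5%
north, 15 min: L 16.5%, remainder 38.0%
south-east, 20 min: L 12.6%, remainder 41.9%

On this reckoning, even if J held the whole remainder, X would stay ahead in north and in south-east.

The forecast gives X at 45% in north and X at 45% in south-east, since “neither J nor L should overtake X”.

North gives X at 46.8% with L at 17.0%; south-east gives X at 48.2% with L at 12.4%.

    X ⇌ J (K = 0.803, k = 0.00168 s⁻¹)
    2 Z ⇌ L (K = 315 M⁻¹, k = 0.342 M⁻¹ s⁻¹)
    Z → D (k = 4.23 × 10⁻⁷ s⁻¹)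
    Z + X → Q (k = 0.0280 M⁻¹ s⁻¹)
    Z → X (k = 0.00868 s⁻¹)

In north at 15.0 min, X is still made 1.29 times as fast as it is used up, each step taken net. Now read the same flask as north later, at 40 min. The same h and the same start give L 4.27%, and that later reading holds 3.45%. X then stands at 51.6%, and J at 40.3%.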